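A faster-reacting hand cannot keep its share of the substrate unless something refills it. So two times matter here, one for each hand.

all flasks: precatalyst 2.2 mM; impurity 2.1 mM
- noon: left-handed substrate 0.20 M; right-handed substrate 0.20 M; coupling partner 0.50 M; free catalyst 5 mM; the very flask that is asked about, followed so far
- winter: left-handed substrate 0.13 M; right-handed substrate 0.13 M; coupling partner 0.50 M; free catalyst 5 mM; run made earlier
- flask: left-handed substrate 0.20 M; right-handed substrate 0.20 M; coupling partner 0.500 M; free catalyst 5.0 mM; time 3.0 h

noon run (percent of the left-handed substrate and right-handed substrate together charged)

| time / min | left-handed product / % | right-handed product / % |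
|---|---|---|
| 12.0 | 8.7 | 0.8 |
| 25.0 | 14.2 | 1.5 |
| 40.0 | 18.7 | 3.3 |
| 50.0 | 22.4 | 4.0 |
| 60.0 | 25.7 | 4.6 |
| 80.0 | 28.0 | 5.8 |
| 90.0 | 30.4 | 6.0 |

winter run (percent of the left-handed substrate and right-handed substrate together charged)

| time / h | left-handed product / % | right-handed product / % |
|---|---|---|
| 0.167 | 7.5 | 1.7 |
| 0.500 | 16.4 | 2.9 |
| 0.833 | 22.7 | 4.7 |
| 1.33 | 29.2 | 6.5 |
| 2.00 | 35.9 | 9.1 |
| 2.50 | 39.4 | 10.6 |
| 3.00 | 42.4 | 11.6 |

(scatter of a reading: 0.5 percentage points)

1. left-handed product and right-handed product together, in percent of the left-handed substrate and right-handed substrate charged together, at 3.0 h
2. excess of left-handed product over right-handed product in the product at 3.0 h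
3. whether the exchange between left-handed substrate and right-handed substrate keeps pace with the reaction: how far the product's excess at 3.0 h gets from its value without exchange to its value with instant exchange (above 80% keeps pace, below 20% hardly takes part, else lags behind)

- free catalyst is single-handed; left-handed substrate and right-handed substrate are mirror images of each other, charged as a racemate, each of them at the stated concentration
- an excess is the difference of the two amounts in percent of their sum
- an excess is below zero if the other one leads

Each hand is half of the charge, so without exchange the part of it left is one minus twice its product reading. In the winter run at 3.00 h, that gives a mean half-life of 1.10 h for the left-handed substrate and 7.88 h for the right-handed one. Their ratio, the longer half-life over the shorter, is the selectivity factor, call it s, read here as 7.14. The noon run at 90.0 min reads 7.33, the same within scatter.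

Instant exchange would keep the two pools equal, so the product's excess would stay at (s−1)/(s+1), or 75.4%. But the winter run has fallen to 57.0%, so the pools are separating. My guide for the noon flask is that winter reading, with 54.0% of product, perhaps a little less.

The forecast said 52.5% (49.5% to 55.5%) and an excess of 58% (54% to 62%), with the excess falling “as plain kinetic resolution predicts”, and its verdict on the exchange was: hardly takes part.

The noon flask gives 51.2% with an excess of 59.2%, and the exchange hardly takes part, covering 3.2% of the way.

    left-handed substrate + racemization catalyst ⇌ right-handed substrate + racemization catalyst, rate k1*[racemization catalyst]*[left-handed substrate] forward; the back reaction follows from the equilibrium constant (k = 0.0150 /M/s)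
    coupling partner + free catalyst + right-handed substrate → free catalyst + right-handed product (k = 0.0200 /M²/s)
    free catalyst + impurity → spent catalyst (k = 0.700 /M/s)
    precatalyst → racemization catalyst (k = 2.70 × 10⁻⁵ /s)
    coupling partner + free catalyst + left-handed substrate → free catalyst + left-handed product (k = 0.140 /M²/s)

Put the noon flask's right-handed product, 10.4%, through s, and you get 40.6% of left-handed product against the 40.8% that flask holds. The neighbour charged with 0.0030 M of free catalyst reaches 29.8% of product, with 4.69% right-handed. The same s gives 25.3% of left-handed product, and that neighbour holds 25.1%.

(The runs are calculated for an exercise.)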